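Readings and results are calculated for an exercise; the scatter is artificial.

At 0.250 min the green flask, the one asked about, already reads 30% target, so I start from that pace.

common to all: starting material 10 mM

| run | protic impurity | free enzyme | temperature | remark | time |
|---|---|---|---|---|---|
| green | 3 mM | 1 µM | 5 °C | the very flask that is asked about, followed so far |  |
| violet | 3 mM | 1 µM | 0 °C | run made earlier |  |
| flask | 3.00 mM | 1.0 µM | 5 °C |  | 5.0 min |

| green: time / min | green: target / % | violet: time / min | violet: target / % |
|---|---|---|---|
| 0.250 | 30 | 0.250 | 28 |
| 0.833 | 54 | 0.833 | 54 |
| 1.33 | 52 | 1.33 | 50 |
| 2.00 | 50 | 2.00 | 47 |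
| 3.00 | 49 | 3.00 | 46 |
| 4.00 | 47 | 4.00 | 45 |

(each reading ± 2 percentage points)

- north-west: at 5.0 min raise the temperature by 20 K, then wait 5.0 min
- north: at 5.0 min add free enzyme, 100% of the amount charged, then wait 5.0 min
- north-east: at 5.0 min take out 90% of the target then present, then wait 5.0 min
- south-east: change nothing and wait 5.0 min more

- removed target is counted in
- steps thought possible: free enzyme -> unfolded enzyme; starting material + free enzyme -> target + free enzyme; free enzyme + target -> spent catalyst; starting material + protic impurity -> quenched substrate; target + free enzyme <-> isomer of the product + free enzyme
- additions bring no volume worth counting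

* target, in percent of the starting material first charged, at 5.0 min
* what to do for the largest gain in target; "none" if nothing gains more than 2 percentage points (north-west / north / north-east / south-east / none)
* target present, with what was taken out counted in, in percent of the starting material first charged, after north-west
* target present, with what was taken out counted in, in percent of the starting material first charged, after north-east

I fold the givens into one number. Each free enzyme owes 10000 turnovers for one charge, and the first green reading shows 12000 min⁻¹. Over 5.0 min that makes 6.00. This N, the charges turned over in the time at the opening pace, is a Damköhler number. It stands above one, and one charge's worth of turnovers fits into 0.833 min, close to the highest green reading at 0.833 min. So I expect starting material to be the limiting reagent, and I expect no gain from north.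

One number is not enough, though. After that highest reading the green target falls 7 percentage points by 4.00 min, at 0.0184 of the opening pace. This fall may mean that the free enzyme is nearly stopped, or that target and isomer of the product stand near balance, or both, and N cannot part these. The readings from 2.00 min on run 50%, 49%, 47%. I commit to 49% for now. They differ by 3 points at a scatter of 2 points, so I read no clear further change, choose none and keep both options near that figure.

The forecast gives 46.5%, then 44% after north-west and 51% after north-east. It chooses north-east: “Taking out target pulls the equilibrium back”. There it differs from me.

The flask gives 48.8%, 48.8% after north-west and 49.0% after north-east, and the best choice is none.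

    free enzyme → unfolded enzyme (k = 6.76 × 10⁻⁴ s⁻¹, Ea = 253 kJ mol⁻¹)
    starting material + free enzyme → target + free enzyme, rate k2*[starting material]*[free enzyme]/(1 + ([starting material]/Km2) + ([target]/Kp2)) (0.417 mM, 4.08 mM, k = 7.54 × 10⁵ M⁻¹ s⁻¹, Ea = 27.0 kJ mol⁻¹)
    free enzyme + target → spent catalyst (k = 5.33 M⁻¹ s⁻¹, Ea = 46.0 kJ mol⁻¹)
    starting material + protic impurity → quenched substrate (k = 2.75 M⁻¹ s⁻¹, Ea = 48.0 kJ mol⁻¹)
    target + free enzyme ⇌ isomer of the product + free enzyme, rate k5*[free enzyme]*[target] forward; the back reaction follows from the equilibrium constant (K = 0.895, k = 52200 M⁻¹ s⁻¹, Ea = 23.0 kJ mol⁻¹, ΔH = −11.0 kJ mol⁻¹)
    (constants at 5 °C)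

At 5.00 min the flask holds 0.0416% free enzyme and 96.7% spent catalyst, as shares of the catalyst charged. Its starting material stands at 0.0216% of the charge, with N at 6.00. At the same pace, the neighbour flask with 17 mM starting material has N of 3.53, still above one. Yet its free enzyme ends at 0%, with 13% of its starting material left.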